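The route rests on cutting the C5–O1 bond of the butenolide ring (O1–C2–C3–C4–C5). This exposes a 2-methoxy-3-arylglutaconic half-acid. Its C5–H is α to the methyl ester and, through C3=C4, vinylogously α to the C2 carboxyl, and the carboxylate oxygen sits exactly a five-membered ring away. One catalytic oxidation with a chiral ammonium hypoiodite joins these two nucleophilic sites. It closes the ring and creates the only stereocentre, quaternary C5, from a racemic, geometry-indifferent precursor. That precursor carries TIPS-capped phenols and a bromine where the prenyl group will stand. It is assembled by Claisen acylation, enol triflate/Reformatsky coupling and C5 benzylation.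

Key step: step 10

Assumption: the sense of induction of the spiro ammonium salt on this new substrate class cannot be predicted, so whichever of its two equally accessible mirror-image forms furnishes (R)-19 is the one used.

Conventions: lactone numbering (O1, C2, C3, C4, C5) is kept for all open-chain compounds. Ring A is the aryl group on C4, ring B is the arene of the C5 benzyl group, and TIPS is triisopropylsilyl.

Design remarks:
- Both phenols are carried as TIPS ethers rather than smaller silyl ethers. A phenol set free under hypoiodite would be dearomatised, for ring A by ipso attack of the C2 carboxylate.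
- The brominated benzyl group is attached by alkylation after the only palladium step that precedes the key step. The aryl bromide therefore meets zerovalent palladium only when it is meant to react.
- Alkene geometries of the open-chain compounds are drawn as expected. The other isomers serve equally well, because steps 8 and 10 pass through delocalised anions.

Step 1
Reactants: 1 methoxyacetic acid
Product: 2 tert-butyl methoxyacetate
Conditions: isobutene (excess), H2SO4 (cat), CH2Cl2, sealed flask, rt
Reagents that add atoms: isobutene, CC(C)=C
Why: Acid-catalysed addition of a carboxylic acid to isobutene is the standard tert-butyl esterification and gives an ester that resists self-condensation and can later be removed without base.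

Step 2
Reactants: 3 methyl 4-hydroxybenzoate
Product: 4 methyl 4-(triisopropylsilyloxy)benzoate
Conditions: TIPSCl, imidazole, DMF, rt
Reagents that add atoms: triisopropylsilyl chloride, CC(C)[Si](Cl)(C(C)C)C(C)C
Why: Imidazole-promoted silylation of a phenol installs a group that should withstand enolates, methoxide, carbonate and hypoiodite and still leave with fluoride at the end.

Step 3
Reactants: 2 tert-butyl methoxyacetate; 4 methyl 4-(triisopropylsilyloxy)benzoate
Product: 6 tert-butyl 2-methoxy-3-oxo-3-[4-(triisopropylsilyloxy)phenyl]propanoate (racemic), via lithium enolate 5 (not isolated)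
Conditions: LDA (2.3 equiv), 2 (2.2 equiv), THF, −78 °C; then 4, −78 → 0 °C; aq NH4Cl
Reagents that add atoms: none
Why: Crossed Claisen condensation: the lithium enolate of a tert-butyl ester does not self-condense, 4 is the only acceptor and has no α-hydrogen, and the surplus enolate deprotonates 6 as it forms and so drives the acylation, the new α-centre being labile and irrelevant.

Step 4
Reactants: 6 tert-butyl 2-methoxy-3-oxo-3-[4-(triisopropylsilyloxy)phenyl]propanoate
Product: 8 tert-butyl (E)-2-methoxy-3-[4-(triisopropylsilyloxy)phenyl]-3-(trifluoromethylsulfonyloxy)prop-2-enoate, via sodium enolate 7 (not isolated)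
Conditions: NaH, Et2O, 0 °C; then Tf2O, −78 → 0 °C
Reagents that add atoms: triflic anhydride, O=S(=O)(OS(=O)(=O)C(F)(F)F)C(F)(F)F
Why: O-Sulfonylation of a β-keto ester enolate is the standard entry to β-triflyloxy acrylates; the sodium chelate between the two carbonyl oxygens should place OTf cis to the ester, which already matches the C2/C5-cis arrangement wanted later.

Step 5
Reactants: 8 enol triflate; 9 methyl bromoacetate
Product: 11 1-tert-butyl 5-methyl (Z)-2-methoxy-3-[4-(triisopropylsilyloxy)phenyl]pent-2-enedioate, via Reformatsky reagent 10 (not isolated)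
Conditions: 9 (3 equiv), Zn dust, Me3SiCl (cat), THF, 40 °C; then 8, Pd(PPh3)4 (5 mol %), THF, 60 °C
Reagents that add atoms: none
Why: Negishi-type cross-coupling of a Reformatsky reagent with an electron-poor alkenyl triflate, in which zerovalent palladium inserts readily into the C–OTf bond and the small CH2 nucleophile eases bond formation at the fully substituted alkene carbon C4, with retention of geometry.

Step 6
Reactants: 12 2-bromo-4-methylphenol
Product: 13 (2-bromo-4-methylphenoxy)triisopropylsilane
Conditions: TIPSCl, imidazole, DMF, rt → 40 °C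
Reagents that add atoms: triisopropylsilyl chloride, CC(C)[Si](Cl)(C(C)C)C(C)C
Why: Imidazole-promoted silylation of a phenol, which tolerates the ortho bromine.

Step 7
Reactants: 13 (2-bromo-4-methylphenoxy)triisopropylsilane
Product: 14 [2-bromo-4-(bromomethyl)phenoxy]triisopropylsilane
Conditions: NBS, 2,2′-azobis(isobutyronitrile) (cat), PhCF3, 85 °C; used without storage
Reagents that add atoms: N-bromosuccinimide, O=C1CCC(=O)N1Br
Why: Wohl–Ziegler bromination: the radical chain abstracts the weakest C–H bond, that of the benzylic methyl group, while the non-polar medium, the ring bromine and the bulky silyl ether suppress ionic ring bromination.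

Step 8
Reactants: 11 glutaconate diester; 14 [2-bromo-4-(bromomethyl)phenoxy]triisopropylsilane
Product: 16 1-tert-butyl 5-methyl (Z)-4-[3-bromo-4-(triisopropylsilyloxy)benzyl]-2-methoxy-3-[4-(triisopropylsilyloxy)phenyl]pent-2-enedioate (racemic at C5), via lithium dienolate 15 (not isolated)
Conditions: LiHMDS (1.05 equiv), THF, −78 °C; then 14 (1.0 equiv), −78 → 0 °C
Reagents that add atoms: none
Why: Alkylation of a glutaconate anion (vinylogous malonate alkylation): of the two nucleophilic termini C5 is a CH whereas C3 is fully substituted and flanked by OMe and the tert-butyl ester, so the benzylic bromide should be taken up at C5, giving a racemic centre that step 10 erases anyway.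

Step 9
Reactants: 16 benzylated glutaconate diester
Product: 17 (Z)-4-[3-bromo-4-(triisopropylsilyloxy)benzyl]-2,5-dimethoxy-5-oxo-3-[4-(triisopropylsilyloxy)phenyl]pent-2-enoic acid (glutaconic half-acid, racemic at C5, C2 and C5 cis)
Conditions: CF3CO2H/CH2Cl2 (1:4), 0 °C → rt; toluene azeotrope
Reagents that add atoms: none
Why: Acidolysis of the tert-butyl ester by E1-type loss of isobutene frees only the C2 carboxyl and should leave the methyl ester, the aryl TIPS ethers, the aryl bromide and the captodative enol ether untouched.

Step 10
Reactants: 17 glutaconic half-acid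
Product: 19 methyl (R)-2-[3-bromo-4-(triisopropylsilyloxy)benzyl]-4-methoxy-5-oxo-3-[4-(triisopropylsilyloxy)phenyl]-2,5-dihydrofuran-2-carboxylate, via C5 iodide 18 (not isolated)
Conditions: 2,6-bis[3,5-bis(trifluoromethyl)phenyl]-3,3′,5,5′-tetrahydro-4,4′-spirobi[dinaphth[2,1-c:1′,2′-e]azepinium] iodide (10 mol %, both axes of like configuration, the enantiomer chosen to give (R)-19), cumene hydroperoxide (2 equiv), K2CO3 (0.5 equiv), toluene, 0 °C → rt, dark
Reagents that add atoms: none
Why: Proposed new method: cumene hydroperoxide oxidises the iodide of the salt to hypoiodite, which stays paired with the chiral cation; 17 enters as its ammonium carboxylate (or as the acyl hypoiodite), loses the C5 proton, and the anion delocalised over C3–C4–C5 is iodinated at C5 to give 18, whose C2 carboxylate expels iodide and so returns the catalyst. The closest known reaction types are the enantioselective ammonium hypoiodite/peroxide cycloetherifications α to ketones, which build fully substituted C–O centres, and the racemic Bu4NI/peroxide α-oxylactonisation of keto acids, whereas an ester-based vinylogous malonate has not been shown to enter this manifold. The butenolide ring (O1–C2–C3–C4–C5) closes in the 5-exo-tet mode, O1 attacking C5 anti to the exocyclic C–I bond, which is possible only from the isomer with C2 and C5 cis on C3=C4. Both C5 epimers and both alkene isomers of 17 drain into the same planar anion, so C5 is set by the face that the ion-paired binaphthyl cation leaves open to iodine transfer and is passed on with inversion, (S)-18 giving (R)-19. The step needs C5 rather than C3 functionalisation: C3 is fully substituted, iodine placed there would sit on an α-methoxy carbon from which it is readily lost again, and only a leaving group on C5 lies within reach of the carboxylate for a five-membered conjugated lactone. It also needs the rest of the molecule to ignore electrophilic iodine, which the TIPS-capped phenols (no dearomatisation) and the bromine standing in for the prenyl alkene secure.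

Step 11
Reactants: 19 bromo butenolide; 20 3-methylbut-2-enylboronic acid pinacol ester
Product: 21 methyl (R)-4-methoxy-2-[3-(3-methylbut-2-enyl)-4-(triisopropylsilyloxy)benzyl]-5-oxo-3-[4-(triisopropylsilyloxy)phenyl]-2,5-dihydrofuran-2-carboxylate
Conditions: 20 (2 equiv), Pd(dppf)Cl2 (5 mol %), K3PO4 (3 equiv), THF/H2O (20:1), 55 °C
Reagents that add atoms: none
Why: Suzuki–Miyaura coupling of an aryl bromide with an allyl-type boronate: after transmetalation the prenyl group should settle on palladium through its primary carbon, the more so beside the bulky ortho OTIPS group, so that reductive elimination gives the linear prenyl arene, while C5 carries no hydrogen and cannot epimerise under the mild phosphate base.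

Step 12
Reactants: 21 prenylated bis-silyl butenolide
Product: 22 methyl (R)-2-[4-hydroxy-3-(3-methylbut-2-enyl)benzyl]-3-(4-hydroxyphenyl)-4-methoxy-5-oxo-2,5-dihydrofuran-2-carboxylate
Conditions: Bu4NF/AcOH (1:1, 2.5 equiv each), THF, 0 °C
Reagents that add atoms: none
Why: Fluoride-driven cleavage of both aryl silyl ethers (strong Si–F bond), buffered with acetic acid so that no free phenoxide or fluoride base attacks the lactone or methyl ester and no acid strong enough to cyclise the o-prenylphenol to a chroman is present.

Compound list
1 | methoxyacetic acid | COCC(=O)O | starting material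
2 | tert-butyl methoxyacetate | COCC(=O)OC(C)(C)C | intermediate
3 | methyl 4-hydroxybenzoate | COC(=O)c1ccc(O)cc1 | starting material
4 | methyl 4-(triisopropylsilyloxy)benzoate | COC(=O)c1ccc(O[Si](C(C)C)(C(C)C)C(C)C)cc1 | intermediate
5 | chelated lithium enolate of 2 (OMe cis to OLi) | [Li+].[O-]/C(OC(C)(C)C)=C\OC | intermediate
6 | tert-butyl 2-methoxy-3-oxo-3-[4-(triisopropylsilyloxy)phenyl]propanoate (racemic) | COC(C(=O)OC(C)(C)C)C(=O)c1ccc(O[Si](C(C)C)(C(C)C)C(C)C)cc1 | intermediate
7 | chelated sodium enolate of 6 (ONa cis to the ester) | [Na+].[O-]/C(c1ccc(O[Si](C(C)C)(C(C)C)C(C)C)cc1)=C(/OC)C(=O)OC(C)(C)C | intermediate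
8 | tert-butyl (E)-2-methoxy-3-[4-(triisopropylsilyloxy)phenyl]-3-(trifluoromethylsulfonyloxy)prop-2-enoate | FC(F)(F)S(=O)(=O)O/C(c1ccc(O[Si](C(C)C)(C(C)C)C(C)C)cc1)=C(/OC)C(=O)OC(C)(C)C | intermediate
9 | methyl bromoacetate | COC(=O)CBr | starting material
10 | bromo(2-methoxy-2-oxoethyl)zinc (Reformatsky reagent) | COC(=O)C[Zn]Br | intermediate
11 | 1-tert-butyl 5-methyl (Z)-2-methoxy-3-[4-(triisopropylsilyloxy)phenyl]pent-2-enedioate | COC(=O)C/C(c1ccc(O[Si](C(C)C)(C(C)C)C(C)C)cc1)=C(/OC)C(=O)OC(C)(C)C | intermediate
12 | 2-bromo-4-methylphenol | Cc1ccc(O)c(Br)c1 | starting material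
13 | (2-bromo-4-methylphenoxy)triisopropylsilane | Cc1ccc(O[Si](C(C)C)(C(C)C)C(C)C)c(Br)c1 | intermediate
14 | [2-bromo-4-(bromomethyl)phenoxy]triisopropylsilane | BrCc1ccc(O[Si](C(C)C)(C(C)C)C(C)C)c(Br)c1 | intermediate
15 | lithium dienolate of 11 (charge spread over C3, C5 and both ester groups, geometry not fixed) | [Li+].COC([O-])=CC(c1ccc(O[Si](C(C)C)(C(C)C)C(C)C)cc1)=C(OC)C(=O)OC(C)(C)C | intermediate
16 | 1-tert-butyl 5-methyl (Z)-4-[3-bromo-4-(triisopropylsilyloxy)benzyl]-2-methoxy-3-[4-(triisopropylsilyloxy)phenyl]pent-2-enedioate (racemic at C5) | COC(=O)C(Cc1ccc(O[Si](C(C)C)(C(C)C)C(C)C)c(Br)c1)/C(c1ccc(O[Si](C(C)C)(C(C)C)C(C)C)cc1)=C(/OC)C(=O)OC(C)(C)C | intermediate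
17 | glutaconic half-acid, (Z), racemic at C5, C2 and C5 cis | COC(=O)C(Cc1ccc(O[Si](C(C)C)(C(C)C)C(C)C)c(Br)c1)/C(c1ccc(O[Si](C(C)C)(C(C)C)C(C)C)cc1)=C(/OC)C(=O)O | intermediate
18 | (S)-C5 iodide of 17 (ammonium carboxylate in the flask, drawn as the acid) | COC(=O)[C@@](/C(c1ccc(O[Si](C(C)C)(C(C)C)C(C)C)cc1)=C(/OC)C(=O)O)(Cc1ccc(O[Si](C(C)C)(C(C)C)C(C)C)c(Br)c1)I | intermediate
19 | methyl (R)-2-[3-bromo-4-(triisopropylsilyloxy)benzyl]-4-methoxy-5-oxo-3-[4-(triisopropylsilyloxy)phenyl]-2,5-dihydrofuran-2-carboxylate | COC(=O)[C@]1(Cc2ccc(O[Si](C(C)C)(C(C)C)C(C)C)c(Br)c2)OC(=O)C(OC)=C1c1ccc(O[Si](C(C)C)(C(C)C)C(C)C)cc1 | intermediate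
20 | 3-methylbut-2-enylboronic acid pinacol ester | CC(C)=CCB1OC(C)(C)C(C)(C)O1 | starting material
21 | methyl (R)-4-methoxy-2-[3-(3-methylbut-2-enyl)-4-(triisopropylsilyloxy)benzyl]-5-oxo-3-[4-(triisopropylsilyloxy)phenyl]-2,5-dihydrofuran-2-carboxylate | COC(=O)[C@]1(Cc2ccc(O[Si](C(C)C)(C(C)C)C(C)C)c(CC=C(C)C)c2)OC(=O)C(OC)=C1c1ccc(O[Si](C(C)C)(C(C)C)C(C)C)cc1 | intermediate
22 | methyl (R)-2-[4-hydroxy-3-(3-methylbut-2-enyl)benzyl]-3-(4-hydroxyphenyl)-4-methoxy-5-oxo-2,5-dihydrofuran-2-carboxylate | COC(=O)[C@]1(Cc2ccc(O)c(CC=C(C)C)c2)OC(=O)C(OC)=C1c1ccc(O)cc1 | target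

Total step count: 12.
Longest linear sequence: 9 (steps 1, 3, 4, 5, 8, 9, 10, 11, 12).

Steps most likely to fail

1. Step 10.
   - What may go wrong:
     - Removal of the C5 proton may be sluggish once the acid is ionised.
     - Iodine transfer may show little facial bias.
     - The tertiary allylic C–I bond may ionise before ring closure, which would wash out the stereochemical information.
     - The half-acid may decarboxylate through its deconjugated tautomer.
   - Fallback with known chemistry, setting out from 16. KHMDS in THF at −78 °C gives the potassium dienolate F1. This is hydroxylated at C5 with an enantiopure (camphorsulfonyl)oxaziridine (reagent-controlled enolate hydroxylation, Davis oxidation) to the (R)-configured C5 carbinol F2.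
   - CF3CO2H in CH2Cl2 then removes the tert-butyl group, and the C5 hydroxyl acylates on C2. This comes back to the route at 19.
   - If reagent control proves insufficient, a racemic N-sulfonyloxaziridine is used and the enantiomers of 19 are separated on a chiral stationary phase.

2. Step 11.
   - What may go wrong:
     - Allyl transposition may attach the side chain through its tertiary carbon.
     - Oxidative addition beside the OTIPS group may be slow.
     - The C5 methyl ester may be saponified and then lose CO2.
   - Fallback setting out from 19. A base-free Stille coupling with allyltributylstannane (Pd(PPh3)4, toluene, 100 °C) gives the allyl arene F3, for which no regiochemical question exists.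
   - Cross-metathesis with excess 2-methylbut-2-ene (second-generation Grubbs catalyst, CH2Cl2, 40 °C) converts allyl into prenyl without touching the tetrasubstituted ring alkene. This comes back to the route at 21.

3. Step 5.
   - What may go wrong:
     - Transmetalation or reductive elimination may be slow at the fully substituted alkenyl palladium centre.
     - The acidic product may protonate the zinc enolate.
     - The triflate may hydrolyse back to the keto ester.
   - Fallback setting out from 6, which bypasses the triflate. Reformatsky addition of 10 to the aryl ketone, with zinc chelated by the ketone and the α-methoxy group, is the classical entry to 3-hydroxyglutarates from β-keto esters. It gives the tertiary carbinol F4.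
   - (CF3CO)2O/Et3N converts this into the trifluoroacetate F5, and DBU eliminates it in the same flask by an E1cB process. This comes back to the route at 11. The C4=C5 tautomer, if formed, gives the same dienolate 15.

Further compounds
F1 | step 10 | potassium dienolate of 16 (geometry not fixed) | [K+].COC([O-])=C(Cc1ccc(O[Si](C(C)C)(C(C)C)C(C)C)c(Br)c1)C(c1ccc(O[Si](C(C)C)(C(C)C)C(C)C)cc1)=C(OC)C(=O)OC(C)(C)C
F2 | step 10 | 1-tert-butyl 5-methyl (R,E)-4-[3-bromo-4-(triisopropylsilyloxy)benzyl]-4-hydroxy-2-methoxy-3-[4-(triisopropylsilyloxy)phenyl]pent-2-enedioate | COC(=O)[C@@](O)(Cc1ccc(O[Si](C(C)C)(C(C)C)C(C)C)c(Br)c1)/C(c1ccc(O[Si](C(C)C)(C(C)C)C(C)C)cc1)=C(/OC)C(=O)OC(C)(C)C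
F3 | step 11 | methyl (R)-2-[3-allyl-4-(triisopropylsilyloxy)benzyl]-4-methoxy-5-oxo-3-[4-(triisopropylsilyloxy)phenyl]-2,5-dihydrofuran-2-carboxylate | COC(=O)[C@]1(Cc2ccc(O[Si](C(C)C)(C(C)C)C(C)C)c(CC=C)c2)OC(=O)C(OC)=C1c1ccc(O[Si](C(C)C)(C(C)C)C(C)C)cc1
F4 | step 5 | 1-tert-butyl 5-methyl 3-hydroxy-2-methoxy-3-[4-(triisopropylsilyloxy)phenyl]pentanedioate (diastereomer mixture, racemic) | COC(=O)CC(O)(c1ccc(O[Si](C(C)C)(C(C)C)C(C)C)cc1)C(OC)C(=O)OC(C)(C)C
F5 | step 5 | trifluoroacetate of F4 | COC(=O)CC(OC(=O)C(F)(F)F)(c1ccc(O[Si](C(C)C)(C(C)C)C(C)C)cc1)C(OC)C(=O)OC(C)(C)C
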